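Read the end first. You have two earlier runs and one new flask, and in each the substrate ends up as target and as the isomer of the product.

| flask | substrate | remark | time |
|---|---|---|---|
| green | 0.0034 M | run made earlier |  |
| grey | 0.0075 M | run made earlier |  |
| flask | 0.0050 M |  | 8.0 min |

- green (time / min: isomer of the product / %, target / %): 0.667: 1.0, 7.4; 1.33: 4.9, 18.4; 3.00: 7.6, 37.2; 8.00: 14.4, 64.2
- grey (time / min: isomer of the product / %, target / %): 0.667: 0.3, 7.2; 1.33: 2.1, 17.6; 3.00: 8.3, 36.7; 8.00: 14.4, 61.7

(readings scatter by 1 percentage point)

- ratio of isomer of the product to target at 15 s
- ratio of isomer of the product to target at 80 s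
- ratio of isomer of the product to target at 8.0 min
- which of isomer of the product and target there is more of at 8.0 min



At 8.00 min isomer over target reads 0.224 in the green run and 0.233 in the grey run, although the charges differ by a factor of 2.21. Pooled, this gives a plateau ratio of 0.229, so I expect target to lead in the flask at 8.0 min.

The time 80 s is the second reading, where green gives 0.266 and grey 0.119. You might interpolate by charge, but at 3.00 min the order reverses, to 0.204 against 0.226. So I pool again and get 0.194.

The time 15 s lies before any reading, and the first reading doesn't help: isomer stands at 1.0% and 0.3% against a scatter of 1 percentage point. So compare rates at one moment instead. Isomer forms from target and returns at a rate constant b, while fresh target dilutes the ratio at a fractional growth rate g. In a quasi-steady state the ratio is then the plateau ratio times b/(b+g).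

Between the first and third readings g is 0.695 min⁻¹, so the pooled ratio at 80 s gives a return rate b of 3.94 min⁻¹. The objection is that this rests on a gap of 0.0343, close to what the scatter allows, so the value is rough. Early on, target grows as time to the power 1.31, which makes g at 15 s about 5.23 min⁻¹. My ratio there is 0.0983, though a sharper lag in target would lower it.

The forecast, which has the isomer forming “probably by reversible isomerisation”, gives 0.03, 0.16 and 0.23, with target ahead. Its early value stands below mine.

The flask gives 0.101, 0.197 and 0.219, and target leads with 62.7% against 13.7%.

    substrate → intermediate A (k = 0.0240 s⁻¹)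
    intermediate A → target (k = 0.00830 s⁻¹)
    intermediate A ⇌ intermediate B (K = 1.10, k = 0.0170 s⁻¹)
    intermediate B ⇌ intermediate C (K = 7.50, k = 7.80 × 10⁻⁴ s⁻¹)
    intermediate C ⇌ intermediate D (K = 2.60, k = 0.0250 s⁻¹)
    substrate ⇌ dormant form (K = 0.220, k = 0.00580 s⁻¹)
    target ⇌ isomer of the product (K = 0.220, k = 0.0290 s⁻¹)

The reverse step from isomer to target has the largest single effect on the late ratio: the simulated run without it ends at 32.1 instead of 0.219, with the lead turned. In this flask target grows at 0.0891 min⁻¹ between 4.00 min and 8.00 min, far slower than my rough return rate of 3.94 min⁻¹ read off the runs, so dilution hardly counts there, and my estimate, with the plateau ratio also read off the runs, is 0.224. The neighbouring flask with 0.0085 M substrate holds 62.7% target, so my estimated ratio gives 14.0% isomer, and it holds 13.7%.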